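**Assumptions (one line):** 2-butynal is taken as commercially available. The C10 stereocentre is installed with about 90% ee at step 1. The minor C10 series is removed as diastereomers at step 7.

## Retrosynthetic overview
1. Caruifolin B ⇒ bis-TES norbornanone (the C4′-epimer) by silyl removal and epimerisation. That norbornanone comes from a radical [4+2]-type annulation that forms C2–C2′ and C3–C5′: the α′-keto radical of enone monomer **12** adds to cyclopentadiene monomer **14**, and the resulting allyl radical closes 5-exo onto C5′.
2. Both halves come from one 5-7-5 guaianolide 4-en-3-one (**12**). It is used directly (α′-bromide) or converted to the cyclopentadiene by Luche reduction and dehydration.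
3. Enone **12** comes from an intramolecular Pauson–Khand reaction of a lactone-tethered 1,8-enyne, which closes the cycloheptane and the cyclopentenone together.
4. The enyne's trans,trans-lactone comes from SmI2 ketyl–enoate coupling of 2-butynal with an enoate built from (R)-2-methylglycidol, which supplies C10.
5. Ring order: γ-lactone, then cycloheptane plus cyclopentenone, then the bridged norbornanone.

## Route

**Step 1**
Reactants: 1 methallyl alcohol
Product: 2 (R)-2-methylglycidol, (2R)-(2-methyloxiran-2-yl)methanol
Conditions: Ti(OiPr)4 (10 mol%), D-(−)-DET (12 mol%), TBHP, 3 Å MS, CH2Cl2, −20 °C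
Reagents that add atoms: tert-butyl hydroperoxide, CC(C)(C)OO (supplies the epoxide O)
Why: Sharpless asymmetric epoxidation of the 2-substituted allylic alcohol sets the quaternary carbinol centre that becomes C10.

**Step 2**
Reactants: 2 (R)-2-methylglycidol; 3 allylmagnesium bromide
Product: 4 (2S)-2-methylhex-5-ene-1,2-diol
Conditions: 3 (3 equiv), CuI (10 mol%), THF, −40 °C → 0 °C
Reagents that add atoms: allylmagnesium bromide (3), C=CC[Mg]Br
Why: Cu-catalysed Grignard opening occurs by SN2 at the unhindered epoxide CH2 (future C9), so C10 is untouched. The allyl unit supplies C8 and C7, and the terminal =CH2 is lost later.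

**Step 3**
Reactants: 4 diol; 5 ethyl methacrylate
Product: 6 ethyl (2E,6S)-6,7-dihydroxy-2,6-dimethylhept-2-enoate
Conditions: 5 (5 equiv), Hoveyda–Grubbs II (5 mol%), CH2Cl2, 40 °C
Reagents that add atoms: ethyl methacrylate (5), C=C(C)C(=O)OCC (supplies C11, C12 and C13)
Why: Cross-metathesis of the unhindered terminal alkene with a methacrylate (Type II partner) gives the E-trisubstituted enoate. No second alkene is present, so ring-closing metathesis cannot compete.

**Step 4**
Reactants: 6
Product: 7 ethyl (2E,6S)-6-hydroxy-2,6-dimethyl-7-oxohept-2-enoate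
Conditions: TEMPO (10 mol%), PhI(OAc)2, CH2Cl2, 25 °C
Reagents that add atoms: none
Why: TEMPO oxidation is selective for the primary alcohol over the tertiary one. The α-quaternary aldehyde cannot epimerise.

**Step 5**
Reactants: 7
Product: 8 ethyl (2E,6S)-6-hydroxy-2,6-dimethylocta-2,7-dienoate
Conditions: Ph3P=CH2 (from Ph3PCH3Br, KOtBu; 3 equiv), THF, 0 °C
Reagents that add atoms: methylenetriphenylphosphorane, C=P(c1ccccc1)(c1ccccc1)c1ccccc1 (supplies C2, giving the C1=C2 vinyl)
Why: Wittig methylenation installs the vinyl group that becomes the Pauson–Khand alkene. The extra equivalent of ylide covers the free OH.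

**Step 6**
Reactants: 8
Product: 9 triethylsilyl ether of 8, CCOC(=O)/C(C)=C/CC[C@](C)(OSiEt3)C=C
Conditions: TESOTf, 2,6-lutidine, CH2Cl2, −78 → 0 °C
Reagents that add atoms: triethylsilyl triflate, CC[Si](CC)(CC)OS(=O)(=O)C(F)(F)F
Why: The TES group protects the tertiary alcohol through the SmI2, Pauson–Khand and LDA steps. It is removed in the last step.

**Step 7**
Reactants: 9 enoate; 10 2-butynal
Product: 11 all-trans lactone, 3-methyl-4-[3-methyl-3-(triethylsilyloxy)pent-4-en-1-yl]-5-(prop-1-yn-1-yl)dihydrofuran-2-one. The C11 methyl is trans to C8, C8 is trans to the propynyl group, and C10 is S.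
Conditions: SmI2 (2.2 equiv), t-BuOH (2 equiv), THF, −78 °C (10, 1.5 equiv)
Reagents that add atoms: 2-butynal (10), CC#CC=O (supplies C4, C5 and C6)
Why: SmI2 ketyl–olefin coupling: the Sm(III) ketyl of the ynal adds to the enoate β-carbon (C6–C7 bond), t-BuOH protonates the Sm-enolate at C11, and the alkoxide lactonises. An anti TS and a thermodynamic C11 give the all-trans lactone. C10 is remote, so the mirror-related C6/C7/C11 series also forms and is removed by chromatography as the C10-diastereomer.

**Step 8**
Reactants: 11
Product: 12 enone, the 5-7-5 guaian-4-en-3-one-6,12-olide with 11,13-dihydro, trans-fused 6,7-lactone, 10-Me and 10-OTES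
Conditions: Co2(CO)8 (1.1 equiv), CH2Cl2, 25 °C; then NMO (6 equiv), 0 → 25 °C
Reagents that add atoms: carbon monoxide from Co2(CO)8, [C-]#[O+] (supplies C3)
Why: Intramolecular Pauson–Khand reaction of the 1,8-enyne forms C1–C5 and C2–C3 and gives the 2-methylcyclopentenone. C1 is set by the tether stereocentres (H1 cis to Me10). It is the γ-carbon of the enone, so DBU can equilibrate it if needed.

**Step 9**
Reactants: 12
Product: 13 allylic alcohol, the 3-hydroxy-Δ4 analogue of 12 (C3 epimers)
Conditions: NaBH4, CeCl3·7H2O, MeOH, −78 °C
Reagents that add atoms: none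
Why: Luche 1,2-reduction leaves the lactone and OTES intact. C3 is destroyed in the next step, so its configuration is irrelevant.

**Step 10**
Reactants: 13
Product: 14 cyclopentadiene monomer (Δ2,4; C1 is the sp3 carbon), SMILES in the compound list
Conditions: Martin sulfurane, CH2Cl2, −20 °C, 15 min; cold filtration through Et3N-deactivated silica; used immediately
Reagents that add atoms: none
Why: Dehydration of the allylic alcohol can only remove H-2, so it gives the C2=C3/C4=C5 diene. The diene is kept cold because 5-substituted cyclopentadienes undergo 1,5-H shifts that would scramble C1.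

**Step 11**
Reactants: 12
Product: 15 α′-bromoenone (Br at C2, the CH2 next to the ketone)
Conditions: LDA (1.1 equiv), THF, −78 °C; TMSCl; then NBS, −78 °C
Reagents that add atoms: N-bromosuccinimide, O=C1CCC(=O)N1Br (supplies Br)
Why: Kinetic deprotonation at the α′-CH2 gives the cross-conjugated silyl dienol ether, which NBS brominates at C2. The bromide is a radical precursor, and its stereochemistry is lost on radical formation.

**Step 12**
Reactants: 15 α′-bromoenone; 14 cyclopentadiene
Product: 16 bis-TES norbornanone dimer, the C4′-endo-methyl epimer of the target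
Conditions: 15 (1 equiv), 14 (2.5 equiv), (TMS)3SiH (1.3 equiv, syringe pump, ≤0.005 M), Et3B (0.3 equiv)/air, toluene, −20 → 0 °C
Reagents that add atoms: none (the silane supplies only H)
Why: Proposed new method: (TMS)3Si• removes Br from 15 to give the electrophilic α′-keto radical at C2′. This adds to the less hindered terminus C2 of the electron-rich diene 14, on the face anti to the C10 side chain (polarity-matched). The allyl radical C3/C5 then closes 5-exo at C3 onto the enone β-carbon C5′, again from the face anti to C10′, and the resulting α-keto radical (C4′) takes H from the silane. Both new bonds form on the same face of each ring, giving the cis-bridged bicyclo[2.2.1]heptanone with unit 1's ring endo and C2–C3/C2′–C5′ correctly related. Closest known chemistry: Snider α′-keto radical–alkene annulation, Giese addition and 5-exo radical closure to norbornanes. The C4′ methyl is expected endo because H is delivered from the open exo face.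

**Step 13**
Reactants: 16
Product: 17 caruifolin B
Conditions: TBAF (3 equiv), THF, 0 → 25 °C, 3 h
Reagents that add atoms: none
Why: Fluoride removes both TES groups. The basic medium enolises the C3′ ketone toward C4′ only, because C2′ is a bridgehead (Bredt). This epimerises the endo-methyl to the exo-methyl of the target, which avoids a clash with unit 1's ring. C11 and C11′ stay at the thermodynamic trans configuration.

## Compound list
1 | methallyl alcohol | C=C(C)CO | starting material
2 | (R)-2-methylglycidol | OC[C@]1(C)CO1 | intermediate
3 | allylmagnesium bromide | C=CC[Mg]Br | starting material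
4 | (2S)-2-methylhex-5-ene-1,2-diol | C=CCC[C@](C)(O)CO | intermediate
5 | ethyl methacrylate | C=C(C)C(=O)OCC | starting material
6 | ethyl (2E,6S)-6,7-dihydroxy-2,6-dimethylhept-2-enoate | CCOC(=O)/C(C)=C/CC[C@](C)(O)CO | intermediate
7 | ethyl (2E,6S)-6-hydroxy-2,6-dimethyl-7-oxohept-2-enoate | CCOC(=O)/C(C)=C/CC[C@](C)(O)C=O | intermediate
8 | ethyl (2E,6S)-6-hydroxy-2,6-dimethylocta-2,7-dienoate | CCOC(=O)/C(C)=C/CC[C@](C)(O)C=C | intermediate
9 | TES ether of 8 | CCOC(=O)/C(C)=C/CC[C@](C)(O[Si](CC)(CC)CC)C=C | intermediate
10 | 2-butynal | CC#CC=O | starting material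
11 | all-trans propynyl lactone | CC#C[C@H]1OC(=O)[C@@H](C)[C@@H]1CC[C@](C)(O[Si](CC)(CC)CC)C=C | intermediate
12 | 10-OTES guaian-4-en-3-one-6,12-olide | CC1=C2[C@H]3OC(=O)[C@@H](C)[C@@H]3CC[C@](C)(O[Si](CC)(CC)CC)[C@@H]2CC1=O | intermediate
13 | 3-hydroxy-Δ4 allylic alcohol | CC1=C2[C@H]3OC(=O)[C@@H](C)[C@@H]3CC[C@](C)(O[Si](CC)(CC)CC)[C@@H]2CC1O | intermediate
14 | cyclopentadiene monomer | CC1=C2[C@H]3OC(=O)[C@@H](C)[C@@H]3CC[C@](C)(O[Si](CC)(CC)CC)[C@@H]2C=C1 | intermediate
15 | α′-bromoenone | CC1=C2[C@H]3OC(=O)[C@@H](C)[C@@H]3CC[C@](C)(O[Si](CC)(CC)CC)[C@@H]2C(Br)C1=O | intermediate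
16 | bis-TES norbornanone dimer (C4′-endo-Me) | CC1=C2[C@H]3OC(=O)[C@@H](C)[C@@H]3CC[C@](C)(O[Si](CC)(CC)CC)[C@@H]2[C@H]2[C@H]3C(=O)[C@@H](C)[C@]4([C@@H]3[C@@](C)(O[Si](CC)(CC)CC)CC[C@H]3[C@H](C)C(=O)O[C@@H]34)[C@@H]12 | intermediate
17 | caruifolin B | CC1=C2[C@H]3OC(=O)[C@@H](C)[C@@H]3CC[C@](C)(O)[C@@H]2[C@H]2[C@H]3C(=O)[C@H](C)[C@]4([C@@H]3[C@@](C)(O)CC[C@H]3[C@H](C)C(=O)O[C@@H]34)[C@@H]12 | target

**Total steps:** 13 (steps 1–13, with step 11 run in parallel to steps 9–10).
**Longest linear sequence:** 12 steps (1–8, 9, 10, 12, 13).

## Three steps most likely to fail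
1. **Step 12 (radical annulation).** The allyl radical may be reduced before it closes, the cyclopentadiene may isomerise by 1,5-H shifts or dimerise, and the endo/exo outcome is uncertain.
   Fallback: change to a polar biomimetic Diels–Alder. Convert 12 to its 2-silyloxycyclopentadiene (LDA, TMSOTf) and react it with 14 as dienophile under high pressure or with a Lewis acid, then protodesilylate.
2. **Step 7 (SmI2 ketyl–enoate coupling).** The trisubstituted enoate is a poor acceptor, and the propargylic ketyl or the propargylic lactone may be over-reduced or give pinacol products.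
   Fallback: build a stereodefined 5-propynyl-3-methylbutenolide (Sharpless kinetic resolution of hex-1-en-4-yn-3-ol, methacrylate ester, ring-closing metathesis). Then add the C8–C10 fragment by photoredox decarboxylative Giese addition of 4-silyloxy-4-methylhex-5-enoic acid, and epimerise C11.
3. **Step 8 (Pauson–Khand 1,8-enyne).** Seven-membered ring formation is low-yielding, and C1 may come out as the wrong epimer.
   Fallback: close the cycloheptene by ring-closing metathesis of a Δ1(5) diene, then build the cyclopentenone by Nazarov cyclisation of the cycloheptenyl vinyl ketone.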